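**Plan**

1. Numbering: decalin C1–C10 (C8=C9), tether C11–C12, side-chain alkene C13=C14 (CH2OH on C13), allylic C15, lactone carbinol C16. Retrosynthetic cuts, in order: the lactone C(=O)–O and C(=O)–CH= bonds (CO), the bond from the butenolide ring carbon to its CH2OH, then C12–C13.
2. Forward: (+)-sclareolide supplies the whole decalin plus C11–C12 as a homoallylic Grignard reagent (steps 1–3); a seven-carbon diynol carrying C16 is built in steps 4–6.
3. Step 7 joins the chain: the primary hydroxyl on the CH2 attached to the alkyne (the future C13–CH2OH) becomes a magnesium alkoxide and, through a five-membered O–Mg–C14=C13–CH2 ring, steers a copper-catalysed anti-carbomagnesiation, so the C12–C13 bond and the E alkene form in one event.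
4. The same device, now with the C16 alkoxide and the terminal alkyne, installs the ring CH2OH carbon (as CH2Si) and a cis iodide (step 9); Tamao oxidation and carbonylative lactonisation close the butenolide last (steps 10–11).
5. Stereochemistry: C5 and C10 are bought with sclareolide; C16 (R) is set once by chiral phosphoric acid catalysis (step 4) and no bond to it is broken afterwards; both alkene geometries are fixed by the magnesium chelates.

Key step: step 7

Assumption: (R)-TRIP is taken to expose the Re face of 3-(trimethylsilyl)prop-2-ynal as it does for aryl aldehydes; should the sense be opposite, (S)-TRIP is used and nothing else changes.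

**Route**

Step 1
Reactants: 1 (+)-sclareolide
Product: 2 methyl 2-[(4aS,8aS)-2,5,5,8a-tetramethyl-3,4,4a,5,6,7,8,8a-octahydronaphthalen-1-yl]acetate
Conditions: conc. H2SO4, MeOH, reflux; chromatography on AgNO3-impregnated silica gel
Reagents that add atoms: methanol (SMILES: CO)
Why: Acid-mediated lactone methanolysis with E1 elimination (Fischer esterification of the opened acid): the tertiary C8–O bond ionises, the cation loses the axial C9–H, and equilibration in strong acid should favour the tetrasubstituted C8=C9 alkene, while C5 and C10 are not involved.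

Step 2
Reactants: 2 methyl 2-[(4aS,8aS)-2,5,5,8a-tetramethyl-3,4,4a,5,6,7,8,8a-octahydronaphthalen-1-yl]acetate
Product: 3 2-[(4aS,8aS)-2,5,5,8a-tetramethyl-3,4,4a,5,6,7,8,8a-octahydronaphthalen-1-yl]ethan-1-ol
Conditions: LiAlH4, THF, 0 °C to rt
Reagents that add atoms: none
Why: Ester reduction with LiAlH4 gives the primary alcohol, the hindered tetrasubstituted alkene and both stereocenters being inert to hydride.

Step 3
Reactants: 3 2-[(4aS,8aS)-2,5,5,8a-tetramethyl-3,4,4a,5,6,7,8,8a-octahydronaphthalen-1-yl]ethan-1-ol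
Product: 4 (4aS,8aS)-1-(2-bromoethyl)-2,5,5,8a-tetramethyl-3,4,4a,5,6,7,8,8a-octahydronaphthalene
Conditions: CBr4, PPh3, CH2Cl2, 0 °C
Reagents that add atoms: carbon tetrabromide (SMILES: BrC(Br)(Br)Br)
Why: Appel reaction: the oxyphosphonium salt of the primary alcohol is displaced by bromide in an SN2 step under neutral conditions that leave the alkene untouched.

Step 4
Reactants: 5 3-(trimethylsilyl)prop-2-ynal; 6 4,4,5,5-tetramethyl-2-(propa-1,2-dien-1-yl)-1,3,2-dioxaborolane (allenylboronic acid pinacol ester)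
Product: 7 (3R)-1-(trimethylsilyl)hexa-1,5-diyn-3-ol
Conditions: (R)-TRIP [(R)-3,3'-bis(2,4,6-triisopropylphenyl)-1,1'-binaphthyl-2,2'-diyl hydrogen phosphate] (5 mol%), 4 Å molecular sieves, toluene, −20 °C; aqueous work-up
Reagents that add atoms: none
Why: Chiral phosphoric acid-catalysed propargylation of an aldehyde with an allenylboronate: a closed six-membered SE2' transition state, in which the catalyst binds a boronate oxygen and the formyl hydrogen, is expected to expose the Re face of 5 and so set the (R)-carbinol, the only stereocenter made in the route, while leaving a terminal alkyne.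

Step 5
Reactants: 7 (3R)-1-(trimethylsilyl)hexa-1,5-diyn-3-ol
Product: 8 tert-butyldimethyl{[(3R)-1-(trimethylsilyl)hexa-1,5-diyn-3-yl]oxy}silane
Conditions: TBSCl, imidazole, DMF, rt
Reagents that add atoms: tert-butyldimethylsilyl chloride (SMILES: CC(C)(C)[Si](C)(C)Cl)
Why: Silyl ether formation masks the secondary hydroxyl so that it can neither quench nor direct the organometallic reagent of step 7, and the stereocenter is not touched.

Step 6
Reactants: 8 tert-butyldimethyl{[(3R)-1-(trimethylsilyl)hexa-1,5-diyn-3-yl]oxy}silane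
Product: 10 (5R)-5-[(tert-butyldimethylsilyl)oxy]-7-(trimethylsilyl)hepta-2,6-diyn-1-ol, via lithium acetylide 9 (not isolated)
Conditions: n-BuLi, THF, −78 °C; (CH2O)n, −78 °C to rt; aq NH4Cl
Reagents that add atoms: formaldehyde from paraformaldehyde (SMILES: C=O)
Why: Deprotonation of the terminal alkyne (the most acidic C–H) and 1,2-addition of the lithium acetylide to formaldehyde give the 2-alkyn-1-ol whose hydroxyl will direct the key step, the silylated alkyne and the silyl ether being stable at −78 °C.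

Step 7
Reactants: 4 (4aS,8aS)-1-(2-bromoethyl)-2,5,5,8a-tetramethyl-3,4,4a,5,6,7,8,8a-octahydronaphthalene; 10 (5R)-5-[(tert-butyldimethylsilyl)oxy]-7-(trimethylsilyl)hepta-2,6-diyn-1-ol
Product: 14 (2E,5R)-5-[(tert-butyldimethylsilyl)oxy]-2-{2-[(4aS,8aS)-2,5,5,8a-tetramethyl-3,4,4a,5,6,7,8,8a-octahydronaphthalen-1-yl]ethyl}-7-(trimethylsilyl)hept-2-en-6-yn-1-ol, via Grignard reagent 11 (not isolated), via chloromagnesium alkoxide 12 (not isolated), via oxamagnesacycle 13 (not isolated)
Conditions: 4, Mg, THF, 40 °C; separately 10, i-PrMgCl (1.0 equiv), THF, −20 °C; 11 (1.5 equiv) added to 12, CuI (15 mol%), THF/Et2O, −10 °C to rt; aq NH4Cl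
Reagents that add atoms: none
Why: Copper-catalysed, alkoxide-directed anti-carbomagnesiation of a 2-alkyn-1-ol, a known reaction type for primary alkyl Grignard reagents: the alkyl group passes from magnesium to monovalent copper and then to the alkyne carbon nearer the OMgCl group (C13), while the oxygen-bound magnesium takes the distal carbon (C14), so that the adduct is the five-membered O–Mg–C14=C13–CH2 chelate 13. The only ring closed is this transient magnesacycle (the oxygen-bound metal adds to the far alkyne carbon in the endo sense), and the proton quench opens it again with retention at carbon; no ring of the target forms here. No stereocenter is created; the alkene geometry is dictated by the chelate, which holds Mg (then H) cis to CH2OH and therefore the incoming chain cis to C15, that is the E alkene of the target. The step needs regioselectivity (alkyl to the carbon bearing CH2O), anti stereoselectivity and chemoselectivity between the two alkynes, and all three are secured by the single free primary hydroxyl, because the second alkyne is capped by SiMe3 and flanked only by a non-coordinating silyl ether and so has no alkoxide to deliver the metal. The homoallylic Grignard reagent 11 keeps its constitution because its only rearrangement (3-butenyl to cyclopropylcarbinyl and back) is degenerate.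

Step 8
Reactants: 14 (2E,5R)-5-[(tert-butyldimethylsilyl)oxy]-2-{2-[(4aS,8aS)-2,5,5,8a-tetramethyl-3,4,4a,5,6,7,8,8a-octahydronaphthalen-1-yl]ethyl}-7-(trimethylsilyl)hept-2-en-6-yn-1-ol
Product: 15 (2E,5R)-2-{2-[(4aS,8aS)-2,5,5,8a-tetramethyl-3,4,4a,5,6,7,8,8a-octahydronaphthalen-1-yl]ethyl}hept-2-en-6-yne-1,5-diol
Conditions: TBAF (3 equiv), THF, 0 °C to rt
Reagents that add atoms: none
Why: Fluoride-mediated desilylation cleaves the O–Si bond of the silyl ether and the C(sp)–Si bond of the alkynylsilane in one operation, unveiling the secondary propargylic alcohol and the terminal alkyne without touching C16 or the alkenes.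

Step 9
Reactants: 15 (2E,5R)-2-{2-[(4aS,8aS)-2,5,5,8a-tetramethyl-3,4,4a,5,6,7,8,8a-octahydronaphthalen-1-yl]ethyl}hept-2-en-6-yne-1,5-diol
Product: 17 (2E,5R,6E)-6-{[dimethyl(propan-2-yloxy)silyl]methyl}-7-iodo-2-{2-[(4aS,8aS)-2,5,5,8a-tetramethyl-3,4,4a,5,6,7,8,8a-octahydronaphthalen-1-yl]ethyl}hepta-2,6-diene-1,5-diol, via alkenylmagnesium chelate 16 (not isolated)
Conditions: (i-PrO)Me2SiCH2MgCl (5 equiv, made in situ from ClCH2SiMe2(Oi-Pr) and Mg, THF), CuI (15 mol%), THF, 0 °C to rt; then I2, THF, −78 °C; aq Na2S2O3, aq NH4Cl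
Reagents that add atoms: [(isopropoxy)dimethylsilyl]methylmagnesium chloride (SMILES: CC(C)O[Si](C)(C)C[Mg]Cl); iodine (SMILES: [I][I])
Why: Second copper-catalysed, alkoxide-directed anti-carbomagnesiation, now steered by the secondary propargylic alkoxide at C16 (the primary allylic alkoxide has no alkyne within reach): the silylmethyl group, a hydroxymethyl anion equivalent, goes to the internal alkyne carbon and magnesium to the terminal carbon cis to C16, and iodinolysis of the C–Mg bond with retention gives the iodoalkene with iodine cis to the carbinol.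

Step 10
Reactants: 17 (2E,5R,6E)-6-{[dimethyl(propan-2-yloxy)silyl]methyl}-7-iodo-2-{2-[(4aS,8aS)-2,5,5,8a-tetramethyl-3,4,4a,5,6,7,8,8a-octahydronaphthalen-1-yl]ethyl}hepta-2,6-diene-1,5-diol
Product: 18 (2E,5R,6Z)-6-(hydroxymethyl)-7-iodo-2-{2-[(4aS,8aS)-2,5,5,8a-tetramethyl-3,4,4a,5,6,7,8,8a-octahydronaphthalen-1-yl]ethyl}hepta-2,6-diene-1,5-diol
Conditions: KF, KHCO3, 30% aq H2O2, THF/MeOH (1:1), rt; aq Na2S2O3
Reagents that add atoms: hydrogen peroxide (SMILES: OO)
Why: Tamao oxidation: fluoride- and bicarbonate-assisted attack of hydroperoxide on the alkoxysilane and 1,2-shift of the allylic carbon from silicon to oxygen convert CH2–Si into CH2–OH without allylic transposition, the alkenyl iodide, the unconjugated alkenes and C16 being unaffected by basic peroxide.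

Step 11
Reactants: 18 (2E,5R,6Z)-6-(hydroxymethyl)-7-iodo-2-{2-[(4aS,8aS)-2,5,5,8a-tetramethyl-3,4,4a,5,6,7,8,8a-octahydronaphthalen-1-yl]ethyl}hepta-2,6-diene-1,5-diol
Product: 19 (5R)-4-(hydroxymethyl)-5-{(2E)-3-(hydroxymethyl)-5-[(4aS,8aS)-2,5,5,8a-tetramethyl-3,4,4a,5,6,7,8,8a-octahydronaphthalen-1-yl]pent-2-en-1-yl}furan-2(5H)-one
Conditions: PdCl2(PPh3)2 (5 mol%), CO (1 atm), K2CO3, THF, 40 °C
Reagents that add atoms: carbon monoxide (SMILES: [C-]#[O+])
Why: Palladium-catalysed cyclocarbonylation of a (Z)-3-iodoallylic alcohol: oxidative addition of zerovalent palladium into the C–I bond, CO insertion and capture of the acylpalladium by the cis secondary hydroxyl at C16 close the butenolide (5-exo-trig acyl substitution), whereas the CH2OH group trans to the acyl group cannot reach it, and C16 keeps its R configuration.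

**Compound list**

1 | (+)-sclareolide, (3aR,5aS,9aS,9bR)-3a,6,6,9a-tetramethyldecahydronaphtho[2,1-b]furan-2(1H)-one | C[C@]1(OC(=O)C3)[C@H]3[C@@]2(C)CCCC(C)(C)[C@@H]2CC1 | starting material
2 | methyl 2-[(4aS,8aS)-2,5,5,8a-tetramethyl-3,4,4a,5,6,7,8,8a-octahydronaphthalen-1-yl]acetate | CC1=C(CC(=O)OC)[C@@]2(C)CCCC(C)(C)[C@@H]2CC1 | intermediate
3 | 2-[(4aS,8aS)-2,5,5,8a-tetramethyl-3,4,4a,5,6,7,8,8a-octahydronaphthalen-1-yl]ethan-1-ol | CC1=C(CCO)[C@@]2(C)CCCC(C)(C)[C@@H]2CC1 | intermediate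
4 | (4aS,8aS)-1-(2-bromoethyl)-2,5,5,8a-tetramethyl-3,4,4a,5,6,7,8,8a-octahydronaphthalene | CC1=C(CCBr)[C@@]2(C)CCCC(C)(C)[C@@H]2CC1 | intermediate
5 | 3-(trimethylsilyl)prop-2-ynal | C[Si](C)(C)C#CC=O | starting material
6 | 4,4,5,5-tetramethyl-2-(propa-1,2-dien-1-yl)-1,3,2-dioxaborolane (allenylboronic acid pinacol ester) | C=C=CB1OC(C)(C)C(C)(C)O1 | starting material
7 | (3R)-1-(trimethylsilyl)hexa-1,5-diyn-3-ol | C#CC[C@@H](O)C#C[Si](C)(C)C | intermediate
8 | tert-butyldimethyl{[(3R)-1-(trimethylsilyl)hexa-1,5-diyn-3-yl]oxy}silane | C#CC[C@@H](O[Si](C)(C)C(C)(C)C)C#C[Si](C)(C)C | intermediate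
9 | lithium acetylide of 8, [(4R)-4-[(tert-butyldimethylsilyl)oxy]-6-(trimethylsilyl)hexa-1,5-diyn-1-yl]lithium | [Li]C#CC[C@@H](O[Si](C)(C)C(C)(C)C)C#C[Si](C)(C)C | intermediate (not isolated)
10 | (5R)-5-[(tert-butyldimethylsilyl)oxy]-7-(trimethylsilyl)hepta-2,6-diyn-1-ol | OCC#CC[C@@H](O[Si](C)(C)C(C)(C)C)C#C[Si](C)(C)C | intermediate
11 | {2-[(4aS,8aS)-2,5,5,8a-tetramethyl-3,4,4a,5,6,7,8,8a-octahydronaphthalen-1-yl]ethyl}magnesium bromide | CC1=C(CC[Mg]Br)[C@@]2(C)CCCC(C)(C)[C@@H]2CC1 | intermediate (not isolated)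
12 | chloromagnesium (5R)-5-[(tert-butyldimethylsilyl)oxy]-7-(trimethylsilyl)hepta-2,6-diyn-1-olate | Cl[Mg]OCC#CC[C@@H](O[Si](C)(C)C(C)(C)C)C#C[Si](C)(C)C | intermediate (not isolated)
13 | oxamagnesacycle: 2,5-dihydro-1,2-oxamagnesole with Mg bonded to the CH2O oxygen and to C14; C13 carries the 2-[(4aS,8aS)-2,5,5,8a-tetramethyl-3,4,4a,5,6,7,8,8a-octahydronaphthalen-1-yl]ethyl group and C14 the (2R)-2-[(tert-butyldimethylsilyl)oxy]-4-(trimethylsilyl)but-3-yn-1-yl group | CC1=C(CCC2=C(C[C@@H](O[Si](C)(C)C(C)(C)C)C#C[Si](C)(C)C)[Mg]OC2)[C@@]3(C)CCCC(C)(C)[C@@H]3CC1 | intermediate (not isolated)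
14 | (2E,5R)-5-[(tert-butyldimethylsilyl)oxy]-2-{2-[(4aS,8aS)-2,5,5,8a-tetramethyl-3,4,4a,5,6,7,8,8a-octahydronaphthalen-1-yl]ethyl}-7-(trimethylsilyl)hept-2-en-6-yn-1-ol | CC1=C(CC/C(=C\C[C@@H](O[Si](C)(C)C(C)(C)C)C#C[Si](C)(C)C)CO)[C@@]2(C)CCCC(C)(C)[C@@H]2CC1 | intermediate
15 | (2E,5R)-2-{2-[(4aS,8aS)-2,5,5,8a-tetramethyl-3,4,4a,5,6,7,8,8a-octahydronaphthalen-1-yl]ethyl}hept-2-en-6-yne-1,5-diol | CC1=C(CC/C(=C\C[C@@H](O)C#C)CO)[C@@]2(C)CCCC(C)(C)[C@@H]2CC1 | intermediate
16 | alkenylmagnesium chelate: five-membered ring C16–O–Mg–CH=C(CH2SiMe2Oi-Pr) with C16 (R) bonded to the ring alkene carbon; the primary allylic oxygen is present as OMgCl | CC1=C(CC/C(=C\C[C@H]2O[Mg]C=C2C[Si](C)(C)OC(C)C)CO[Mg]Cl)[C@@]3(C)CCCC(C)(C)[C@@H]3CC1 | intermediate (not isolated)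
17 | (2E,5R,6E)-6-{[dimethyl(propan-2-yloxy)silyl]methyl}-7-iodo-2-{2-[(4aS,8aS)-2,5,5,8a-tetramethyl-3,4,4a,5,6,7,8,8a-octahydronaphthalen-1-yl]ethyl}hepta-2,6-diene-1,5-diol | CC1=C(CC/C(=C\C[C@@H](O)/C(C[Si](C)(C)OC(C)C)=C\I)CO)[C@@]2(C)CCCC(C)(C)[C@@H]2CC1 | intermediate
18 | (2E,5R,6Z)-6-(hydroxymethyl)-7-iodo-2-{2-[(4aS,8aS)-2,5,5,8a-tetramethyl-3,4,4a,5,6,7,8,8a-octahydronaphthalen-1-yl]ethyl}hepta-2,6-diene-1,5-diol | CC1=C(CC/C(=C\C[C@@H](O)/C(CO)=C\I)CO)[C@@]2(C)CCCC(C)(C)[C@@H]2CC1 | intermediate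
19 | (5R)-4-(hydroxymethyl)-5-{(2E)-3-(hydroxymethyl)-5-[(4aS,8aS)-2,5,5,8a-tetramethyl-3,4,4a,5,6,7,8,8a-octahydronaphthalen-1-yl]pent-2-en-1-yl}furan-2(5H)-one | CC1=C(CC/C(=C\C[C@H]2OC(=O)C=C2CO)CO)[C@@]2(C)CCCC(C)(C)[C@@H]2CC1 | target

**Step count and risks**

Total step count: 11.
Longest linear sequence: 8 steps (steps 4, 5, 6, 7, 8, 9, 10, 11; the sclareolide branch, steps 1, 2, 3, 7–11, is equally long).

Three steps most likely to fail:

1. Step 7. Transfer of the bulky primary alkyl group to the internal alkyne may be slower than decay of the organocopper species (β-hydride loss, homocoupling), and leakage to syn addition or attack at the silylated alkyne would erode geometry and yield. Fallback (cross-coupling instead of carbometalation; it sets out from 10 and from Grignard reagent 11, and returns at 14): hydroxyl-directed ruthenium-catalysed trans-hydrostannation of 10 ([Cp*RuCl]4 cat., Bu3SnH, CH2Cl2, rt) should place tin on the alkyne carbon next to CH2OH with hydrogen anti, giving (2Z,5R)-5-[(tert-butyldimethylsilyl)oxy]-2-(tributylstannyl)-7-(trimethylsilyl)hept-2-en-6-yn-1-ol F1. Iododestannylation (I2, CH2Cl2, 0 °C) then gives, with retention, (2Z,5R)-5-[(tert-butyldimethylsilyl)oxy]-2-iodo-7-(trimethylsilyl)hept-2-en-6-yn-1-ol F2. Grignard reagent 11 is trapped with 9-methoxy-9-borabicyclo[3.3.1]nonane to give 9-{2-[(4aS,8aS)-2,5,5,8a-tetramethyl-3,4,4a,5,6,7,8,8a-octahydronaphthalen-1-yl]ethyl}-9-borabicyclo[3.3.1]nonane F3, and B-alkyl Suzuki–Miyaura coupling of F2 with F3 (PdCl2(dppf), AsPh3, Cs2CO3, DMF/THF/H2O, rt) gives 14 with the same alkene geometry.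

2. Step 9. The iodine quench may not stop at the C–Mg bond: excess iodine can attack the allylsilane or trigger iodoetherification of the C16 alkoxide onto the C13=C14 alkene. Fallback (carboxylative ring closure without iodine or palladium; it sets out from 15, passes through the same chelate 16 and returns at 19): 16 is quenched with CO2 (−40 °C to rt) and acidified (1 M HCl) to give (2E,4R,6E)-3-{[dimethyl(propan-2-yloxy)silyl]methyl}-4-hydroxy-7-(hydroxymethyl)-9-[(4aS,8aS)-2,5,5,8a-tetramethyl-3,4,4a,5,6,7,8,8a-octahydronaphthalen-1-yl]nona-2,6-dienoic acid F4. F4 lactonises spontaneously to (5R)-4-{[dimethyl(propan-2-yloxy)silyl]methyl}-5-{(2E)-3-(hydroxymethyl)-5-[(4aS,8aS)-2,5,5,8a-tetramethyl-3,4,4a,5,6,7,8,8a-octahydronaphthalen-1-yl]pent-2-en-1-yl}furan-2(5H)-one F5, and Tamao oxidation of F5 (KF, KHCO3, H2O2, THF/MeOH, 0 °C) gives 19, so that 17 and 18 are bypassed. The weak point of this fallback is that the C–Si bond in F5 is vinylogously activated by the lactone, so protodesilylation may compete with oxidation.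

3. Step 1. Ionisation may be incomplete, the cation may re-close to the lactone, and the trisubstituted and exocyclic alkene isomers may form and prove hard to separate. Fallback (stepwise reduction, protection and regioselective dehydration; it sets out from 1 and returns at 3): LiAlH4 (THF, reflux) reduces the lactone to (1R,2R,4aS,8aS)-1-(2-hydroxyethyl)-2,5,5,8a-tetramethyldecahydronaphthalen-2-ol F6. Ac2O/pyridine acetylates only the primary hydroxyl to give 2-[(1R,2R,4aS,8aS)-2-hydroxy-2,5,5,8a-tetramethyldecahydronaphthalen-1-yl]ethyl acetate F7. I2/PPh3 (CH2Cl2, rt) dehydrates the tertiary alcohol to the tetrasubstituted alkene, 2-[(4aS,8aS)-2,5,5,8a-tetramethyl-3,4,4a,5,6,7,8,8a-octahydronaphthalen-1-yl]ethyl acetate F8, and K2CO3/MeOH removes the acetate to give 3.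

**Further compounds**

F1 | step 7 | (2Z,5R)-5-[(tert-butyldimethylsilyl)oxy]-2-(tributylstannyl)-7-(trimethylsilyl)hept-2-en-6-yn-1-ol | CCCC[Sn](CCCC)(CCCC)/C(=C\C[C@@H](O[Si](C)(C)C(C)(C)C)C#C[Si](C)(C)C)CO
F2 | step 7 | (2Z,5R)-5-[(tert-butyldimethylsilyl)oxy]-2-iodo-7-(trimethylsilyl)hept-2-en-6-yn-1-ol | I/C(=C\C[C@@H](O[Si](C)(C)C(C)(C)C)C#C[Si](C)(C)C)CO
F3 | step 7 | 9-{2-[(4aS,8aS)-2,5,5,8a-tetramethyl-3,4,4a,5,6,7,8,8a-octahydronaphthalen-1-yl]ethyl}-9-borabicyclo[3.3.1]nonane | CC1=C(CCB2C3CCCC2CCC3)[C@@]4(C)CCCC(C)(C)[C@@H]4CC1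
F4 | step 9 | (2E,4R,6E)-3-{[dimethyl(propan-2-yloxy)silyl]methyl}-4-hydroxy-7-(hydroxymethyl)-9-[(4aS,8aS)-2,5,5,8a-tetramethyl-3,4,4a,5,6,7,8,8a-octahydronaphthalen-1-yl]nona-2,6-dienoic acid | CC1=C(CC/C(=C\C[C@@H](O)/C(C[Si](C)(C)OC(C)C)=C\C(=O)O)CO)[C@@]2(C)CCCC(C)(C)[C@@H]2CC1
F5 | step 9 | (5R)-4-{[dimethyl(propan-2-yloxy)silyl]methyl}-5-{(2E)-3-(hydroxymethyl)-5-[(4aS,8aS)-2,5,5,8a-tetramethyl-3,4,4a,5,6,7,8,8a-octahydronaphthalen-1-yl]pent-2-en-1-yl}furan-2(5H)-one | CC1=C(CC/C(=C\C[C@H]2OC(=O)C=C2C[Si](C)(C)OC(C)C)CO)[C@@]2(C)CCCC(C)(C)[C@@H]2CC1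
F6 | step 1 | (1R,2R,4aS,8aS)-1-(2-hydroxyethyl)-2,5,5,8a-tetramethyldecahydronaphthalen-2-ol | C[C@]1(O)[C@H](CCO)[C@@]2(C)CCCC(C)(C)[C@@H]2CC1
F7 | step 1 | 2-[(1R,2R,4aS,8aS)-2-hydroxy-2,5,5,8a-tetramethyldecahydronaphthalen-1-yl]ethyl acetate | C[C@]1(O)[C@H](CCOC(C)=O)[C@@]2(C)CCCC(C)(C)[C@@H]2CC1
F8 | step 1 | 2-[(4aS,8aS)-2,5,5,8a-tetramethyl-3,4,4a,5,6,7,8,8a-octahydronaphthalen-1-yl]ethyl acetate | CC1=C(CCOC(C)=O)[C@@]2(C)CCCC(C)(C)[C@@H]2CC1
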